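**Retrosynthetic overview**

1. Numbering as a 1-tetralone: C1 ketone, C3 carbinol, C4a/C8a ring fusion, C5 pyranonyl, C6 isopentyl, C8 phenol; ring A is the benzene ring, ring B the cyclohexanone.
2. The route rests on the 1,3-placed C1 ketone and C3 carbinol of ring B. C1 hangs on C8a beside C4a, and C4 on C4a can carry a 2-silyloxyallyl unit (C3, C2). A rhodium-catalysed addition of the aldehyde C1–H bond across C2=C3 then makes C1–C2 and C3–H, closes ring B last and sets C3.
3. The hydroacylation precursor is cut at the C5–pyranone bond (Negishi coupling of an arylzinc with 6-chloro-4-(methoxymethoxy)pyran-2-one, made from malonyl dichloride) and at the enol ether C3=C2 bond (Petasis methylenation of a silyl arylacetate). The aldehyde is masked as an aminal during these steps.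
4. Ring A is bought as methyl 3,5-dihydroxyphenylacetate, which already holds C4 and C3. Formylation gives C1, triflation and alkyl Negishi coupling give the C6 isopentyl group, and bromination para to the C8 ether marks C5.
5. Ring order: ring A (bought), pyranone ring (made apart, joined to C5), ring B (key step); one acidic step then removes the silyl and both methoxymethyl groups.

Key step: step 13

Assumption: which antipode of DTBM-SEGPHOS delivers hydride to the face of C3 that gives (R) is not known for a 2-silyloxyallyl group; the (R)-ligand is written and the (S)-ligand is taken if a trial run shows the opposite sense.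

**Route**

Step 1
Reactants: 1 methyl 2-(3,5-dihydroxyphenyl)acetate
Product: 2 methyl 2-(2-formyl-3,5-dihydroxyphenyl)acetate
Conditions: POCl3, DMF, MeCN, 0 °C → rt; then H2O, 50 °C
Reagents that add atoms: N,N-dimethylformamide CN(C)C=O; water O
Why: Vilsmeier–Haack formylation of the resorcinol ring should go, as with orcinol, to the position beside the side chain that is ortho to one hydroxyl and para to the other, and the iminium salt is hydrolysed on work-up.

Step 2
Reactants: 2 methyl 2-(2-formyl-3,5-dihydroxyphenyl)acetate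
Product: 3 methyl 2-[2-formyl-3-hydroxy-5-(trifluoromethanesulfonyloxy)phenyl]acetate
Conditions: PhNTf2, Et3N, CH2Cl2, 0 °C → rt
Reagents that add atoms: N-phenylbis(trifluoromethanesulfonimide) O=S(=O)(N(c1ccccc1)S(=O)(=O)C(F)(F)F)C(F)(F)F
Why: O-sulfonylation should take the phenol para to the formyl group, which is the more acidic one and is not hydrogen-bonded, while the ortho hydroxyl is held in a chelate with the aldehyde.

Step 3
Reactants: 3 methyl 2-[2-formyl-3-hydroxy-5-(trifluoromethanesulfonyloxy)phenyl]acetate
Product: 4 methyl 2-[2-formyl-3-(methoxymethoxy)-5-(trifluoromethanesulfonyloxy)phenyl]acetate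
Conditions: MOMCl, i-Pr2NEt, CH2Cl2, 0 °C → rt
Reagents that add atoms: chloromethyl methyl ether COCCl
Why: O-alkylation of the remaining phenol gives the methoxymethyl acetal, which is stable to the organometallic and basic steps that follow.

Step 4
Reactants: 4 methyl 2-[2-formyl-3-(methoxymethoxy)-5-(trifluoromethanesulfonyloxy)phenyl]acetate; 5 (3-methylbutyl)zinc bromide
Product: 6 methyl 2-[2-formyl-3-(methoxymethoxy)-5-(3-methylbutyl)phenyl]acetate
Conditions: Pd(dppf)Cl2 (3 mol %), THF, 50 °C
Reagents that add atoms: none
Why: Negishi coupling of the electron-poor aryl triflate with a primary alkylzinc halide tolerates the aldehyde and the ester, and the dppf ligand favours reductive elimination over β-hydride elimination.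

Step 5
Reactants: 6 methyl 2-[2-formyl-3-(methoxymethoxy)-5-(3-methylbutyl)phenyl]acetate
Product: 7 methyl 2-[2-bromo-6-formyl-5-(methoxymethoxy)-3-(3-methylbutyl)phenyl]acetate
Conditions: NBS, MeCN, 0 °C → rt, dark
Reagents that add atoms: N-bromosuccinimide O=C1CCC(=O)N1Br
Why: Electrophilic aromatic bromination should go to the free position para to the methoxymethoxy group (the future C5), which is also meta to the formyl group, in preference to the position ortho to the ether.

Step 6
Reactants: 7 methyl 2-[2-bromo-6-formyl-5-(methoxymethoxy)-3-(3-methylbutyl)phenyl]acetate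
Product: 8 methyl 2-[2-bromo-6-(1,3-dimethylimidazolidin-2-yl)-5-(methoxymethoxy)-3-(3-methylbutyl)phenyl]acetate
Conditions: MeNHCH2CH2NHMe, 4 Å MS, toluene, 80 °C
Reagents that add atoms: N,N'-dimethylethane-1,2-diamine CNCCNC
Why: Condensation of the aldehyde with the secondary diamine gives the imidazolidine (aminal protection), which is inert to silanolate, Cp2Ti=CH2 and alkyllithium and can later be opened by water at near-neutral pH.

Step 7
Reactants: 8 methyl 2-[2-bromo-6-(1,3-dimethylimidazolidin-2-yl)-5-(methoxymethoxy)-3-(3-methylbutyl)phenyl]acetate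
Product: 10 tert-butyldimethylsilyl 2-[2-bromo-6-(1,3-dimethylimidazolidin-2-yl)-5-(methoxymethoxy)-3-(3-methylbutyl)phenyl]acetate, via potassium carboxylate 9 (not isolated)
Conditions: KOSiMe3, THF, rt; then TBSCl, 0 °C → rt; KCl filtered off, no aqueous work-up
Reagents that add atoms: potassium trimethylsilanolate C[Si](C)(C)[O-].[K+]; tert-butyldimethylsilyl chloride CC(C)(C)[Si](C)(C)Cl
Why: Nucleophilic ester cleavage by trimethylsilanolate gives the anhydrous potassium carboxylate, and its O-silylation forms the silyl ester without any acid that would open the aminal.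

Step 8
Reactants: 10 tert-butyldimethylsilyl 2-[2-bromo-6-(1,3-dimethylimidazolidin-2-yl)-5-(methoxymethoxy)-3-(3-methylbutyl)phenyl]acetate
Product: 11 2-{3-bromo-2-[2-(tert-butyldimethylsilyloxy)prop-2-en-1-yl]-6-(methoxymethoxy)-4-(3-methylbutyl)phenyl}-1,3-dimethylimidazolidine
Conditions: Cp2TiMe2, toluene, 65 °C, dark; filtration through basic alumina
Reagents that add atoms: dimethyltitanocene Cp2TiMe2 [CH3-].[CH3-].[Ti+4].C1=C[CH-]C=C1.C1=C[CH-]C=C1
Why: Petasis methylenation of the silyl ester carbonyl by Cp2Ti=CH2 gives the enol silyl ether with the double bond fixed at the terminal carbon, a regiochemistry that enolisation of the corresponding benzyl methyl ketone would not secure.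

Step 9
Reactants: 12 malonyl dichloride (two molecules)
Product: 15 6-chloro-4-hydroxy-2H-pyran-2-one, via pyranone carbonyl chloride 13 (not isolated), via pyranone carboxylic acid 14 (not isolated)
Conditions: neat, rt, 3 d; then H2O, 1,4-dioxane, 60 °C
Reagents that add atoms: none
Why: Self-condensation of malonyl dichloride (C-acylation of one molecule by another, then closure of an enol oxygen onto an acid chloride) gives the chloropyranone acid chloride, and hydrolysis followed by decarboxylation of the vinylogous β-keto acid leaves the 6-chloro-4-hydroxypyranone.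

Step 10
Reactants: 15 6-chloro-4-hydroxy-2H-pyran-2-one
Product: 16 6-chloro-4-(methoxymethoxy)-2H-pyran-2-one
Conditions: MOMCl, i-Pr2NEt, CH2Cl2, 0 °C
Reagents that add atoms: chloromethyl methyl ether COCCl
Why: O-alkylation of the acidic 4-hydroxyl with the hard chloromethyl ether gives the vinylogous methoxymethyl ester, which removes the acidic proton before the organozinc coupling and the rhodium step.

Step 11
Reactants: 11 2-{3-bromo-2-[2-(tert-butyldimethylsilyloxy)prop-2-en-1-yl]-6-(methoxymethoxy)-4-(3-methylbutyl)phenyl}-1,3-dimethylimidazolidine; 16 6-chloro-4-(methoxymethoxy)-2H-pyran-2-one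
Product: 19 6-{2-[2-(tert-butyldimethylsilyloxy)prop-2-en-1-yl]-3-(1,3-dimethylimidazolidin-2-yl)-4-(methoxymethoxy)-6-(3-methylbutyl)phenyl}-4-(methoxymethoxy)-2H-pyran-2-one, via aryllithium 17 (not isolated), via arylzinc chloride 18 (not isolated)
Conditions: t-BuLi (2.1 equiv), THF, −78 °C; ZnCl2, −78 °C → rt; 16, Pd2(dba)3 (2.5 mol %), SPhos (10 mol %), THF, 50 °C; filtration through basic alumina
Reagents that add atoms: none
Why: Bromine–lithium exchange and transmetalation to zinc give an arylzinc that does not attack the lactone, and Negishi coupling at the activated C6–Cl bond of the pyranone with a bulky biarylphosphine should join the pyranone to the di-ortho-substituted C5.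

Step 12
Reactants: 19 6-{2-[2-(tert-butyldimethylsilyloxy)prop-2-en-1-yl]-3-(1,3-dimethylimidazolidin-2-yl)-4-(methoxymethoxy)-6-(3-methylbutyl)phenyl}-4-(methoxymethoxy)-2H-pyran-2-one
Product: 20 2-[2-(tert-butyldimethylsilyloxy)prop-2-en-1-yl]-6-(methoxymethoxy)-3-[4-(methoxymethoxy)-2-oxo-2H-pyran-6-yl]-4-(3-methylbutyl)benzaldehyde
Conditions: SiO2, H2O, CH2Cl2, rt
Reagents that add atoms: water O
Why: Hydrolysis of the strained, di-ortho-substituted aminal should take place on wet silica gel at near-neutral pH, where the enol silyl ether and both methoxymethyl groups are kept.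

Step 13
Reactants: 20 2-[2-(tert-butyldimethylsilyloxy)prop-2-en-1-yl]-6-(methoxymethoxy)-3-[4-(methoxymethoxy)-2-oxo-2H-pyran-6-yl]-4-(3-methylbutyl)benzaldehyde
Product: 21 (3R)-3-(tert-butyldimethylsilyloxy)-8-(methoxymethoxy)-5-[4-(methoxymethoxy)-2-oxo-2H-pyran-6-yl]-6-(3-methylbutyl)-3,4-dihydronaphthalen-1(2H)-one
Conditions: [Rh(cod)Cl]2 (2.5 mol %), (R)-DTBM-SEGPHOS (5.5 mol %), AgBF4 (5 mol %), THF, rt, AgCl filtered off; then 20, 2,6-di-tert-butylpyridine (10 mol %), THF, 60 °C
Reagents that add atoms: none
Why: Proposed new method: the aldehyde C–H bond of 20 adds oxidatively to the cationic monovalent rhodium–bisphosphine complex, the acyl hydride of trivalent rhodium inserts the tethered enol silyl ether with hydride going to the silyloxy-bearing C3 and rhodium to the terminal C2, and C–C reductive elimination from the seven-membered acyl alkyl rhodacycle forms C1–C2. The closest known reaction is the rhodium-catalysed enantioselective endo hydroacylation of ortho-allylbenzaldehydes bearing 1,1-disubstituted alkenes to 3-substituted 1-tetralones; a silyloxy group as the 2-substituent of the alkene is the extension. Ring B closes in a formal 6-endo mode, because the 5-exo path would need a tertiary α-silyloxyalkyl rhodium and would build a quaternary centre. The C3 stereocentre is set by the chiral bisphosphine, which selects the enantioface of the alkene in the hydride insertion. The step needs endo regioselectivity (secured by the 1,1-disubstitution), face selectivity (ligand) and chemoselectivity against decarbonylation, β-silyloxy elimination, double-bond migration and Lewis-acid aldol closure; the ortho C8 ether that can chelate rhodium, the bulky silyl group, the wide ligand and the silver-free, base-buffered catalyst solution are meant to secure the last of these.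

Step 14
Reactants: 21 (3R)-3-(tert-butyldimethylsilyloxy)-8-(methoxymethoxy)-5-[4-(methoxymethoxy)-2-oxo-2H-pyran-6-yl]-6-(3-methylbutyl)-3,4-dihydronaphthalen-1(2H)-one
Product: 22 (3R)-3,8-dihydroxy-5-(4-hydroxy-2-oxo-2H-pyran-6-yl)-6-(3-methylbutyl)-3,4-dihydronaphthalen-1(2H)-one
Conditions: HCl (1.25 M in MeOH), 0 °C → rt
Reagents that add atoms: none
Why: Acid-catalysed acetal exchange removes both methoxymethyl groups and methanolysis removes the silyl ether in one operation without touching C3, the temperature being kept low so that the β-hydroxy ketone does not dehydrate to the naphthol.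

**Compound list**

1 | methyl 2-(3,5-dihydroxyphenyl)acetate | COC(=O)Cc1cc(O)cc(O)c1 | starting material
2 | methyl 2-(2-formyl-3,5-dihydroxyphenyl)acetate | COC(=O)Cc1cc(O)cc(O)c1C=O | intermediate
3 | methyl 2-[2-formyl-3-hydroxy-5-(trifluoromethanesulfonyloxy)phenyl]acetate | COC(=O)Cc1cc(OS(=O)(=O)C(F)(F)F)cc(O)c1C=O | intermediate
4 | methyl 2-[2-formyl-3-(methoxymethoxy)-5-(trifluoromethanesulfonyloxy)phenyl]acetate | COC(=O)Cc1cc(OS(=O)(=O)C(F)(F)F)cc(OCOC)c1C=O | intermediate
5 | (3-methylbutyl)zinc bromide | CC(C)CC[Zn]Br | starting material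
6 | methyl 2-[2-formyl-3-(methoxymethoxy)-5-(3-methylbutyl)phenyl]acetate | COC(=O)Cc1cc(CCC(C)C)cc(OCOC)c1C=O | intermediate
7 | methyl 2-[2-bromo-6-formyl-5-(methoxymethoxy)-3-(3-methylbutyl)phenyl]acetate | COC(=O)Cc1c(Br)c(CCC(C)C)cc(OCOC)c1C=O | intermediate
8 | methyl 2-[2-bromo-6-(1,3-dimethylimidazolidin-2-yl)-5-(methoxymethoxy)-3-(3-methylbutyl)phenyl]acetate | COC(=O)Cc1c(Br)c(CCC(C)C)cc(OCOC)c1C1N(C)CCN1C | intermediate
9 | potassium 2-[2-bromo-6-(1,3-dimethylimidazolidin-2-yl)-5-(methoxymethoxy)-3-(3-methylbutyl)phenyl]acetate | [K+].[O-]C(=O)Cc1c(Br)c(CCC(C)C)cc(OCOC)c1C1N(C)CCN1C | intermediate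
10 | tert-butyldimethylsilyl 2-[2-bromo-6-(1,3-dimethylimidazolidin-2-yl)-5-(methoxymethoxy)-3-(3-methylbutyl)phenyl]acetate | CC(C)(C)[Si](C)(C)OC(=O)Cc1c(Br)c(CCC(C)C)cc(OCOC)c1C1N(C)CCN1C | intermediate
11 | 2-{3-bromo-2-[2-(tert-butyldimethylsilyloxy)prop-2-en-1-yl]-6-(methoxymethoxy)-4-(3-methylbutyl)phenyl}-1,3-dimethylimidazolidine | C=C(O[Si](C)(C)C(C)(C)C)Cc1c(Br)c(CCC(C)C)cc(OCOC)c1C1N(C)CCN1C | intermediate
12 | malonyl dichloride | O=C(Cl)CC(=O)Cl | starting material
13 | 6-chloro-4-hydroxy-2-oxo-2H-pyran-3-carbonyl chloride | O=C(Cl)c1c(O)cc(Cl)oc1=O | intermediate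
14 | 6-chloro-4-hydroxy-2-oxo-2H-pyran-3-carboxylic acid | OC(=O)c1c(O)cc(Cl)oc1=O | intermediate
15 | 6-chloro-4-hydroxy-2H-pyran-2-one | Oc1cc(Cl)oc(=O)c1 | intermediate
16 | 6-chloro-4-(methoxymethoxy)-2H-pyran-2-one | COCOc1cc(Cl)oc(=O)c1 | intermediate
17 | aryllithium from 11 (lithium in place of bromine) | [Li]c1c(CC(=C)O[Si](C)(C)C(C)(C)C)c(C2N(C)CCN2C)c(OCOC)cc1CCC(C)C | intermediate
18 | arylzinc chloride from 17 | Cl[Zn]c1c(CC(=C)O[Si](C)(C)C(C)(C)C)c(C2N(C)CCN2C)c(OCOC)cc1CCC(C)C | intermediate
19 | 6-{2-[2-(tert-butyldimethylsilyloxy)prop-2-en-1-yl]-3-(1,3-dimethylimidazolidin-2-yl)-4-(methoxymethoxy)-6-(3-methylbutyl)phenyl}-4-(methoxymethoxy)-2H-pyran-2-one | C=C(O[Si](C)(C)C(C)(C)C)Cc1c(-c2cc(OCOC)cc(=O)o2)c(CCC(C)C)cc(OCOC)c1C1N(C)CCN1C | intermediate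
20 | 2-[2-(tert-butyldimethylsilyloxy)prop-2-en-1-yl]-6-(methoxymethoxy)-3-[4-(methoxymethoxy)-2-oxo-2H-pyran-6-yl]-4-(3-methylbutyl)benzaldehyde | C=C(O[Si](C)(C)C(C)(C)C)Cc1c(-c2cc(OCOC)cc(=O)o2)c(CCC(C)C)cc(OCOC)c1C=O | intermediate
21 | (3R)-3-(tert-butyldimethylsilyloxy)-8-(methoxymethoxy)-5-[4-(methoxymethoxy)-2-oxo-2H-pyran-6-yl]-6-(3-methylbutyl)-3,4-dihydronaphthalen-1(2H)-one | CC(C)CCc1cc(OCOC)c2c(c1-c1cc(OCOC)cc(=O)o1)C[C@@H](O[Si](C)(C)C(C)(C)C)CC2=O | intermediate
22 | (3R)-3,8-dihydroxy-5-(4-hydroxy-2-oxo-2H-pyran-6-yl)-6-(3-methylbutyl)-3,4-dihydronaphthalen-1(2H)-one | CC(C)CCc1cc(O)c2c(c1-c1cc(O)cc(=O)o1)C[C@@H](O)CC2=O | target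

**Step count**

Total steps: 14. Longest linear sequence: 12 steps (steps 1–8 and 11–14, from 1 to 22); steps 9 and 10 form the pyranone branch.

**Steps most likely to fail**

1. Step 13 (proposed new method). Several processes may compete with the ring closure:
   - loss of the silyloxy group by β-elimination from the alkylrhodium intermediate;
   - migration of the double bond into conjugation with ring A;
   - closure of the enol silyl ether onto the aldehyde under Lewis acid or fluoride from the counter-ion;
   - decarbonylation;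
   - poor enantioface selection.

   The fallback sets out from 20 and uses a thiol-catalysed radical-chain hydroacylation (polarity-reversal catalysis; tert-dodecanethiol, di-tert-butyl hyponitrite, 1,4-dioxane, 60 °C). The thiyl radical abstracts the aldehydic hydrogen, the aroyl radical adds to the terminal C2 of the electron-rich enol silyl ether in the 6-endo sense, and the thiol returns hydrogen to the tertiary α-silyloxy radical at C3. This should give the racemic silyl ether of the protected tetralone F1. Its enantiomers are separated by preparative chromatography on a chiral stationary phase into 21 and the (3S)-antipode F2, which is discarded. The route is rejoined at 21.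

2. Step 8. The silyl ester may be hydrolysed by traces of water before it is methylenated, and the enol silyl ether may be protodesilylated or isomerised on isolation. The fallback sets out from ester 8. Chloromethyllithium, made in the flask from ICH2Cl and MeLi·LiBr in THF at −78 °C in the presence of 8, adds once to the ester and gives the chloromethyl ketone F3. Reductive silylation with zinc dust, TBSCl and TMEDA in THF then forms the zinc enolate only at the carbon that carried chlorine and silylates it on oxygen. The route is rejoined at 11.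

3. Step 11. The aryllithium may be quenched by the benzylic and allylic CH2 group next to it, transmetalation and coupling at the di-ortho-substituted C5 may be slow, and the organometallic may attack the pyranone. The fallback reverses the polarity of the coupling, so that no aryllithium or arylzinc is made from 11. Chloropyranone 16 is stannylated with (Bu3Sn)2 and Pd(PPh3)4 in toluene at 100 °C to give 4-(methoxymethoxy)-6-(tributylstannyl)-2H-pyran-2-one F4. A Stille coupling of F4 with bromide 11 (Pd[P(t-Bu)3]2, CuI, 1,4-dioxane, 80 °C) then forms the C5–pyranone bond. The route is rejoined at 19.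

**Further compounds**

F1 | step 13 | racemic 3-(tert-butyldimethylsilyloxy)-8-(methoxymethoxy)-5-[4-(methoxymethoxy)-2-oxo-2H-pyran-6-yl]-6-(3-methylbutyl)-3,4-dihydronaphthalen-1(2H)-one | CC(C)CCc1cc(OCOC)c2c(c1-c1cc(OCOC)cc(=O)o1)CC(O[Si](C)(C)C(C)(C)C)CC2=O
F2 | step 13 | (3S)-3-(tert-butyldimethylsilyloxy)-8-(methoxymethoxy)-5-[4-(methoxymethoxy)-2-oxo-2H-pyran-6-yl]-6-(3-methylbutyl)-3,4-dihydronaphthalen-1(2H)-one | CC(C)CCc1cc(OCOC)c2c(c1-c1cc(OCOC)cc(=O)o1)C[C@H](O[Si](C)(C)C(C)(C)C)CC2=O
F3 | step 8 | 1-[2-bromo-6-(1,3-dimethylimidazolidin-2-yl)-5-(methoxymethoxy)-3-(3-methylbutyl)phenyl]-3-chloropropan-2-one | ClCC(=O)Cc1c(Br)c(CCC(C)C)cc(OCOC)c1C1N(C)CCN1C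
F4 | step 11 | 4-(methoxymethoxy)-6-(tributylstannyl)-2H-pyran-2-one | CCCC[Sn](CCCC)(CCCC)c1cc(OCOC)cc(=O)o1
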